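**Retrosynthetic overview**

1. Target 13 ⇒ diene 12 by ring-closing metathesis across C3=C4. The cyclohexene is the only ring and is closed last.
2. 12 ⇒ ketone 7 + silane 9: the C1–C2 bond joins the ketone carbon to the chlorine-bearing carbon of an (E)-γ-chloroallylsilane (a 1-chloroallyl carbanion equivalent), delivered through an O–Si tether. This one step sets C1 and C2.
3. 7 ⇒ 2 + acrolein 3: syn-aldol (brings both benzoates and sets C5/C6 relative configuration), then kinetic resolution.
4. 2 ⇒ dihydroxyacetone 1 + BzCl; 9 ⇒ (E)-1,3-dichloropropene 8 + HSiCl3.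

Assumption: the target is taken exactly as the given SMILES, i.e. [(1R,2R,5S,6R)-6-(benzoyloxy)-2-chloro-1,5-dihydroxycyclohex-3-en-1-yl]methyl benzoate; compound 1 is drawn as the monomer although it is sold as a dimer that dissociates in solution.

**Route**

Step 1
Reactants: 1 1,3-dihydroxyacetone
Product: 2 2-oxopropane-1,3-diyl dibenzoate
Conditions: BzCl (2.2 equiv), pyridine, CH2Cl2, 0 °C to rt
Reagents that add atoms: benzoyl chloride, O=C(Cl)c1ccccc1
Why: Pyridine-mediated O-benzoylation (Einhorn acylation) of both primary hydroxyls of the monomeric ketone, which is released from the dimer as it reacts; no stereocentre is formed.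

Step 2
Reactants: 2 2-oxopropane-1,3-diyl dibenzoate; 3 acrolein
Product: 6 rac-(3R*,4S*)-4-hydroxy-2-oxohex-5-ene-1,3-diyl dibenzoate, via dibutylboron Z-enolate 4 (not isolated), via dibutylboron aldolate 5 (not isolated)
Conditions: Bu2BOTf (1.1 equiv), iPr2NEt (1.3 equiv), CH2Cl2, −78 °C; 3 (1.5 equiv), −78 to −30 °C; pH 7 buffer, MeOH, 30% H2O2, 0 °C
Reagents that add atoms: none
Why: Boron-mediated aldol addition in which the Z-configured O-boron enolate 4 adds to acrolein through a closed Zimmerman–Traxler chair to give the 3,4-syn aldol as the racemate, the boron being removed from aldolate 5 by buffered H2O2.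

Step 3
Reactants: 6 rac-(3R*,4S*)-4-hydroxy-2-oxohex-5-ene-1,3-diyl dibenzoate
Product: 7 (3R,4S)-4-hydroxy-2-oxohex-5-ene-1,3-diyl dibenzoate
Conditions: Ti(OiPr)4 (0.2 equiv), L-(+)-diisopropyl tartrate (0.24 equiv), t-BuOOH (0.6 equiv), 4 Å molecular sieves, CH2Cl2, −20 °C, to about 55% conversion
Reagents that add atoms: none
Why: Sharpless kinetic resolution of a secondary allylic alcohol, in which the L-(+)-tartrate catalyst epoxidises the (4R)-carbinol enantiomer much faster, so the (3R,4S)-alcohol is recovered in high ee (at most 50% yield) and separated from the more polar epoxy alcohol by chromatography.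

Step 4
Reactants: 8 (E)-1,3-dichloropropene
Product: 9 trichloro[(2E)-3-chloroprop-2-en-1-yl]silane
Conditions: HSiCl3 (1.2 equiv), CuCl (5 mol%), iPr2NEt (1.1 equiv), Et2O, 0 °C to rt; distillation under argon
Reagents that add atoms: trichlorosilane, Cl[SiH](Cl)Cl
Why: Copper-catalysed trichlorosilylation of an allylic chloride (Furuya–Sukawa reaction, as used to make crotyltrichlorosilanes), which replaces only the allylic chloride at its own carbon with retention of the E geometry while the vinylic chloride is inert.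

Step 5
Reactants: 7 (3R,4S)-4-hydroxy-2-oxohex-5-ene-1,3-diyl dibenzoate; 9 trichloro[(2E)-3-chloroprop-2-en-1-yl]silane
Product: 12 [(3R,4R,5R,6S)-5-(benzoyloxy)-3-chloro-4,6-dihydroxyocta-1,7-dien-4-yl]methyl benzoate, via chloroallyl(dichloro)silyl ether 10 (not isolated), via cyclic dichlorosilylene diether 11 (not isolated)
Conditions: 9 (1.3 equiv), iPr2NEt (1.5 equiv), CH2Cl2, −40 to 0 °C; DMF (3 equiv), 0 °C to rt; 1 M aq HCl, THF, 0 °C
Reagents that add atoms: none
Why: Proposed new method: the hydroxyl of 7 is silylated by 9 to give 10, whose silicon binds the ketone oxygen and, activated by DMF, transfers the γ-chloroallyl group through a bridged bicyclic chair–chair transition state (vinyl equatorial on the O–Si–O chelate ring, C5–OBz bond antiperiplanar to the forming bond, chlorine equatorial because the silane is E), so that the chlorine-bearing carbon attacks the carbonyl carbon as a 1-chloroallyl carbanion equivalent and sets C4 (R) and C3 (R) of 12 in one event; the closest known reaction types are Kira–Sakurai allyl- and crotylsilane additions to β-hydroxy ketones, Leighton's tethered aldol–allylation, Kobayashi's DMF-promoted allyltrichlorosilane additions and the Oehlschlager–Brown γ-chloroallylboration of aldehydes.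

Step 6
Reactants: 12 [(3R,4R,5R,6S)-5-(benzoyloxy)-3-chloro-4,6-dihydroxyocta-1,7-dien-4-yl]methyl benzoate
Product: 13 [(1R,2R,5S,6R)-6-(benzoyloxy)-2-chloro-1,5-dihydroxycyclohex-3-en-1-yl]methyl benzoate
Conditions: second-generation Grubbs catalyst RuCl2(=CHPh)(PCy3)(H2IMes) (5 mol%; H2IMes = 1,3-dimesitylimidazolidin-2-ylidene), CH2Cl2 (5 mM), 40 °C
Reagents that add atoms: none
Why: Ring-closing olefin metathesis of the 1,7-diene closes the only ring with loss of ethene, tolerating the free hydroxyls, benzoates and allylic chloride and leaving the four stereocentres untouched (C3, C4, C5, C6 of 12 become C2, C1, C6, C5 of 13).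

**Compound list**

1 | 1,3-dihydroxyacetone (sold as its dimer) | OCC(=O)CO | starting material
2 | 2-oxopropane-1,3-diyl dibenzoate (1,3-dibenzoyloxyacetone) | O=C(COC(=O)c1ccccc1)COC(=O)c1ccccc1 | intermediate
3 | acrolein (prop-2-enal) | C=CC=O | starting material
4 | (1Z)-2-[(dibutylboranyl)oxy]prop-1-ene-1,3-diyl dibenzoate (boron enolate of 2, O–B cis to OBz) | CCCCB(CCCC)O/C(COC(=O)c1ccccc1)=C\OC(=O)c1ccccc1 | intermediate (not isolated)
5 | rac-(3R*,4S*)-4-[(dibutylboranyl)oxy]-2-oxohex-5-ene-1,3-diyl dibenzoate (syn boron aldolate, both enantiomers 1:1) | C=C[C@H](OB(CCCC)CCCC)[C@@H](OC(=O)c1ccccc1)C(=O)COC(=O)c1ccccc1.C=C[C@@H](OB(CCCC)CCCC)[C@H](OC(=O)c1ccccc1)C(=O)COC(=O)c1ccccc1 | intermediate (not isolated)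
6 | rac-(3R*,4S*)-4-hydroxy-2-oxohex-5-ene-1,3-diyl dibenzoate (syn aldol, both enantiomers 1:1) | C=C[C@H](O)[C@@H](OC(=O)c1ccccc1)C(=O)COC(=O)c1ccccc1.C=C[C@@H](O)[C@H](OC(=O)c1ccccc1)C(=O)COC(=O)c1ccccc1 | intermediate
7 | (3R,4S)-4-hydroxy-2-oxohex-5-ene-1,3-diyl dibenzoate | C=C[C@H](O)[C@@H](OC(=O)c1ccccc1)C(=O)COC(=O)c1ccccc1 | intermediate
8 | (E)-1,3-dichloropropene | Cl/C=C/CCl | starting material
9 | trichloro[(2E)-3-chloroprop-2-en-1-yl]silane | Cl/C=C/C[Si](Cl)(Cl)Cl | intermediate
10 | (3R,4S)-4-({dichloro[(2E)-3-chloroprop-2-en-1-yl]silyl}oxy)-2-oxohex-5-ene-1,3-diyl dibenzoate | C=C[C@H](O[Si](Cl)(Cl)C/C=C/Cl)[C@@H](OC(=O)c1ccccc1)C(=O)COC(=O)c1ccccc1 | intermediate (not isolated)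
11 | cyclic dichlorosilylene diether of 12 (2,2-dichloro-1,3,2-dioxasilinane across O-4 and O-6 of 12, configuration as in 12) | C=C[C@H](O2)[C@@H](OC(=O)c1ccccc1)[C@](O[Si]2(Cl)Cl)(COC(=O)c1ccccc1)[C@H](Cl)C=C | intermediate (not isolated)
12 | [(3R,4R,5R,6S)-5-(benzoyloxy)-3-chloro-4,6-dihydroxyocta-1,7-dien-4-yl]methyl benzoate | C=C[C@H](O)[C@@H](OC(=O)c1ccccc1)[C@](O)(COC(=O)c1ccccc1)[C@H](Cl)C=C | intermediate
13 | [(1R,2R,5S,6R)-6-(benzoyloxy)-2-chloro-1,5-dihydroxycyclohex-3-en-1-yl]methyl benzoate | O=C(OC[C@]1(O)[C@H](Cl)C=C[C@H](O)[C@H]1OC(=O)c1ccccc1)c1ccccc1 | target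

**Step count and risks**

Total steps: 6. Longest linear sequence: 5 (steps 1, 2, 3, 5, 6); step 4 is a one-step side branch.

Steps most likely to fail:

- **Step 5 (tethered γ-chloroallylation).** The silyl-tethered transfer of a chloroallyl group to a ketone is untested, and the chloroallylsilane may be too weak a nucleophile or the β-silyloxy ketone may eliminate. The fallback sets out from 7 and returns at 12, and replaces tether delivery by an open, reagent-geometry-controlled addition. Silylation of the hydroxyl (Et3SiOTf, 2,6-lutidine, CH2Cl2, −78 °C) gives (3R,4S)-2-oxo-4-[(triethylsilyl)oxy]hex-5-ene-1,3-diyl dibenzoate F1. Addition of (Z)-(3-chloroallyl)-9-borabicyclo[3.3.1]nonane, made at −95 °C from allyl chloride, LiN(c-C6H11)2 and B-methoxy-9-borabicyclo[3.3.1]nonane and then BF3·OEt2 (the Oehlschlager–Brown way to Z-γ-chloroallylboranes), gives the boron borinate of the adduct F2. Ethanolamine cleaves it to the 6-O-triethylsilyl ether of 12 F3, and HF·pyridine in THF at 0 °C removes the silyl group to give 12. Here Felkin–Anh attack anti to the C–OBz bond fixes the carbinol carbon, and the Z-reagent with the large chain equatorial in the chair gives the same chlorohydrin.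

- **Step 3 (kinetic resolution).** A monosubstituted vinyl carbinol epoxidises slowly, and the titanium alkoxide may cause acyl migration or retro-aldol cleavage of the β-hydroxy ketone over the long reaction time. The fallback sets out from 6 and returns at 7 without any reagent-based resolution: the racemate is separated by preparative chromatography on a chiral stationary phase (cellulose tris(3,5-dimethylphenylcarbamate), hexane/i-PrOH) and the (3R,4S) enantiomer is collected; no new compound is made (entry F0).

- **Step 2 (boron aldol).** Enolate geometry of an α-benzoyloxy ketone, and hence the syn:anti ratio, is not secured, and the product can suffer benzoate migration. The fallback sets out from 2 and returns at 6 through an isolated enol silane and an open transition state. Me3SiOTf and Et3N in CH2Cl2 at 0 °C give (1Z)-2-[(trimethylsilyl)oxy]prop-1-ene-1,3-diyl dibenzoate F4. A BF3·OEt2-mediated Mukaiyama aldol addition to 3 at −78 °C and aqueous work-up then give 6, the minor anti isomer being removed by chromatography.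

**Further compounds**

F1 | step 5 | (3R,4S)-2-oxo-4-[(triethylsilyl)oxy]hex-5-ene-1,3-diyl dibenzoate | C=C[C@H](O[Si](CC)(CC)CC)[C@@H](OC(=O)c1ccccc1)C(=O)COC(=O)c1ccccc1
F2 | step 5 | 9-borabicyclo[3.3.1]nonan-9-yl borinate of F3 (boron on the tertiary oxygen, not isolated) | C=C[C@H](O[Si](CC)(CC)CC)[C@@H](OC(=O)c1ccccc1)[C@](OB2C3CCCC2CCC3)(COC(=O)c1ccccc1)[C@H](Cl)C=C
F3 | step 5 | 6-O-triethylsilyl ether of 12 | C=C[C@H](O[Si](CC)(CC)CC)[C@@H](OC(=O)c1ccccc1)[C@](O)(COC(=O)c1ccccc1)[C@H](Cl)C=C
F0 | step 3 | none | none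
F4 | step 2 | (1Z)-2-[(trimethylsilyl)oxy]prop-1-ene-1,3-diyl dibenzoate | C[Si](C)(C)O/C(COC(=O)c1ccccc1)=C\OC(=O)c1ccccc1
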